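Which finishes higher in monomer in chains: alpha, fed its free monomer over 2.0 min and read at 2.0 min, or eta, given everything at the start and read at 0.50 min?

the same everywhere: initiator 9.7 mM
- red: free monomer 0.050 M (fed, over 2.0 min); transfer agent 1 mM; temperature 105 °C; run made earlier; the fed solution adds 0.20 times the starting volume
- violet: free monomer 0.075 M (fed, over 2.0 min); transfer agent 1 mM; temperature 116 °C; run made earlier; the fed solution adds 0.20 times the starting volume
- amber: free monomer 0.10 M (fed, over 2.0 min); transfer agent 1.5 mM; temperature 105 °C; run made earlier; the fed solution adds 0.20 times the starting volume
- alpha: free monomer 0.10 M (fed, over 2.0 min); transfer agent 1.00 mM; temperature 110 °C; the fed solution adds 0.20 times the starting volume; time 2.0 min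
- eta: free monomer 0.10 M; transfer agent 1.00 mM; temperature 110 °C; everything together at the start, the whole solution of free monomer included, so that from the start the volume is larger by 0.20 times the starting volume; time 0.50 min

| run | time / min | monomer in chains / % |
|---|---|---|
| red | 0.200 | 3 |
| red | 0.333 | 2 |
| red | 0.417 | 5 |
| red | 0.667 | 13 |
| red | 1.00 | 14 |
| red | 1.50 | 22 |
| red | 2.50 | 39 |
| violet | 0.167 | 4 |
| violet | 0.333 | 2 |
| violet | 0.667 | 7 |
| violet | 1.00 | 15 |
| violet | 1.33 | 21 |
| violet | 2.00 | 34 |
| violet | 2.50 | 40 |
| amber | 0.200 | 4 |
| amber | 0.333 | 1 |
| amber | 0.667 | 7 |
| amber | 1.33 | 15 |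
| amber | 2.50 | 32 |

(scatter of a reading: 2 percentage points)

- which one finishes higher in amount of monomer in chains, in percent of the free monomer charged ("neither" within 2 percentage points) (alpha / eta / neither)
- amount of monomer in chains at the end, in percent of the free monomer charged, alpha
- amount of monomer in chains at the end, in percent of the free monomer charged, eta

- a species is counted by the free monomer in it: one homo dimer counts as two
- charges are per starting volume, the dose included; the dosed solution carries all of it
- steps under discussion: 2 free monomer -> homo dimer; free monomer + living end -> monomer in chains + living end; living end + monomer in chains -> dead end; free monomer + initiator -> living end + monomer in chains; living end + transfer agent -> dead chain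
- percentages count the whole charge, also what has not yet gone in

What does one initiator do? By the step on the board, it takes one free monomer into a chain and leaves a living end, with no growth yet.

So what do we reckon first? In alpha and in eta alike, the initiator charge, once reacted, puts 9.70% of the free monomer charged into chains. This ratio of charges, c(initiator) over c(free monomer), I call the start-up floor. The two flasks share it, so I expect them to part by what grows above it.

Where is the weak spot? My reckoning needs eta to reach its floor within 0.50 min. Amber has the same floor, and at 0.667 min, with a third of its monomer delivered, it already reads 7%. That is one reading with its scatter; eta has its whole charge from the start, and I assume it gets there.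

And the growth? Amber's readings climb from 15% to 32% between 1.33 min and 2.50 min, which reads, with their scatter, as a slope of 0.145 min⁻¹ as a fraction of the charge.

Your numbers? Read along that slope, amber gives 24.7% at 2.0 min, and I take this for alpha, though alpha differs from amber in temperature, 110 °C against 105 °C, and in transfer agent, 1.00 mM against 1.5 mM. For eta, floor plus slope over 0.50 min gives, as a rough figure, 17.0%, which is less than my figure for alpha.

The forecast names alpha, with 29% (23% to 35%) and 17% (9% to 27%), and grants eta that “its lag is shorter”. Its alpha stands above mine, its eta beside mine.

The simulation gives alpha higher, 28.4% against 18.3%, both inside the forecast's ranges.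

    2 free monomer → homo dimer (k = 0.190 M⁻¹ s⁻¹, Ea = 60.0 kJ mol⁻¹)
    free monomer + living end → monomer in chains + living end, rate k2*[living end]*[free monomer] (k = 0.930 M⁻¹ s⁻¹, Ea = 46.0 kJ mol⁻¹)
    living end + monomer in chains → dead end (k = 0.0140 M⁻¹ s⁻¹, Ea = 69.0 kJ mol⁻¹)
    free monomer + initiator → living end + monomer in chains (k = 1.80 M⁻¹ s⁻¹, Ea = 43.0 kJ mol⁻¹)
    living end + transfer agent → dead chain (kL = 2.80 M⁻¹ s⁻¹, Ea = 44.0 kJ mol⁻¹)
    (constants at 110 °C)

Has alpha come to rest at 2.00 min? No. Its initiator, the limiting reagent of the starting step, stands at 0.63% of its charge, monomer in chains lies 19 percentage points above the floor, and 39.0% of the free monomer charged remains. At 20.0 min alpha reads 46.5%, 37 points above the floor, with free monomer at 0.0539% and homo dimer up from 32.5% to 49.6%. Eta, with 5.9% of its initiator charge left, lies 8.6 points above the floor at 0.500 min; at 5.00 min it reads 38.3%, 29 points above it, with 2.71% of the free monomer charged left.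

(The runs were computed with constants of no real substance; scatter was added.)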